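## Retrosynthetic overview

1. The isochroman-1-one lactone (O2–C1) is closed last. The C3 oxygen, held until then in a cis-5,6-dihydropyran-2-one, is passed from the side-chain carboxyl to the aryl ester, which frees the (E)-butenoic acid.
2. The plan rests on the benzene ring C4a–C5–C6–C7–C8–C8a with hydroxyls on C5, C6 and C8 and the C1 carbonyl on C8a. C5–C8 and all three oxygens come from 2,4-bis(silyloxy)furan; C4a, C8a and C1 come from an ynoate. Bonds C4a–C5 and C8a–C8 form by [4+2] addition, and the oxygen bridge then opens to the arene.
3. The ynoate is made from a silyl-capped alkyne by protodesilylation and oxidative methoxycarbonylation.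
4. The dihydropyranone carries both stereocentres (C3 and C4 of the target). It comes from an enantioselective glyoxylate hetero-Diels–Alder reaction of a silyl ketene acetal diene with an E-alkynyl terminus, itself made by a Z-selective Ando olefination.
5. Ring order: dihydropyranone, then benzene ring, then isochromanone lactone (with opening of the pyranone).

Key step: step 8

Remarks on the chemistry:
- The pyranone is numbered as 5,6-dihydro-2H-pyran-2-one (O1, C2 carbonyl, C6 bearing the ester) and the target as isochroman-1-one.
- Methyl glyoxylate is assumed to be used as the free aldehyde, freshly distilled from its commercial hemiacetal or oligomer.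
- The CIP descriptor at pyranone C5 changes from S to R when the alkyne loses its silyl group; the geometry does not change.

## Route

Step 1
Reactants: 1 dimethyl maleate; 2 diphenyl phosphite
Product: 3 dimethyl 2-(diphenoxyphosphoryl)butanedioate (racemic)
Conditions: DBU (10 mol%), CH2Cl2, 0 °C → rt
Reagents that add atoms: none
Why: Base-catalysed phospha-Michael (Pudovik-type) addition of the P–H bond across the maleate should give the diaryl phosphonate needed for an Ando olefination, the amidine base avoiding exchange of the phenoxy groups on phosphorus.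

Step 2
Reactants: 3 dimethyl 2-(diphenoxyphosphoryl)butanedioate; 4 3-(trimethylsilyl)prop-2-ynal
Product: 5 dimethyl (2Z)-2-[3-(trimethylsilyl)prop-2-yn-1-ylidene]butanedioate (alkynyl group cis to the ester on the alkene carbon)
Conditions: NaH, THF, 0 °C; then 4, −78 → −20 °C
Reagents that add atoms: none
Why: Ando variant of the Horner–Wadsworth–Emmons reaction, in which the electron-poor diaryl phosphonate should collapse under kinetic control to the Z-enoate, so that the alkynyl group lies cis to the α-ester; any E isomer would be removed by chromatography.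

Step 3
Reactants: 5 dimethyl (2Z)-2-[3-(trimethylsilyl)prop-2-yn-1-ylidene]butanedioate
Product: 6 methyl (2Z)-2-[2-(tert-butyldimethylsilyloxy)-2-methoxyethenyl]-5-(trimethylsilyl)pent-2-en-4-ynoate (silyl ketene acetal diene; alkynyl group trans to the ketene acetal arm; ketene acetal geometry of no consequence)
Conditions: LDA, THF, −78 °C; TBSCl, DMPU, −78 → 0 °C
Reagents that add atoms: tert-butyldimethylsilyl chloride, CC(C)(C)[Si](C)(C)Cl
Why: Kinetic deprotonation of the only acidic position (the CH2 that is α to one ester and allylic to the enyne) and O-silylation of the dienolate should give the 1-alkoxy-1-silyloxy diene, with the existing alkene untouched at low temperature so that the alkynyl group stays on the E terminus.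

Step 4
Reactants: 6 silyl ketene acetal diene; 7 methyl glyoxylate
Product: 9 dimethyl (5S,6S)-2-oxo-5-[(trimethylsilyl)ethynyl]-5,6-dihydro-2H-pyran-4,6-dicarboxylate (cis), via cyclic ortho ester 8 (not isolated)
Conditions: Cu(OTf)2 (10 mol%), (S,S)-tBu-box (11 mol%), CH2Cl2, −78 → −40 °C; then TFA (cat.), 0 °C
Reagents that add atoms: none
Why: Hetero-Diels–Alder reaction of the glyoxylate, held as a five-membered chelate on the Cu(OTf)2–bis(oxazoline) Lewis acid, with the electron-rich diene that its C3 ester biases toward s-cis; attack on the exposed Si face of the aldehyde should set C6 as S, the endo position of the chelated ester over the E-alkynyl terminus should place alkynyl and C6 ester cis (setting C5), and acid then collapses ortho ester 8 to the lactone.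

Step 5
Reactants: 9 cis-lactone with silyl-capped alkyne
Product: 10 dimethyl (5R,6S)-5-ethynyl-2-oxo-5,6-dihydro-2H-pyran-4,6-dicarboxylate (cis)
Conditions: AgNO3 (10 mol%), acetone/H2O, rt, dark
Reagents that add atoms: none
Why: Silver-catalysed protodesilylation of an alkynylsilane runs at neutral pH, which should spare the doubly activated C5–H (γ to the lactone carbonyl and propargylic) that carbonate or unbuffered fluoride would remove.

Step 6
Reactants: 10 terminal alkyne
Product: 11 dimethyl (5R,6S)-5-(3-methoxy-3-oxoprop-1-yn-1-yl)-2-oxo-5,6-dihydro-2H-pyran-4,6-dicarboxylate (cis)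
Conditions: PdCl2 (5 mol%), CuCl2 (2 equiv), NaOAc (2 equiv), CO (1 atm), MeOH, rt
Reagents that add atoms: carbon monoxide, [C-]#[O+]; methanol, CO
Why: Tsuji oxidative alkoxycarbonylation of a terminal alkyne (alkynylpalladium, CO insertion, methanolysis, reoxidation by CuCl2) should give the ynoate without any acetylide base, the acetate buffer being too weak to epimerise C5 or open the lactone.

Step 7
Reactants: 12 tetronic acid
Product: 13 2,4-bis(tert-butyldimethylsilyloxy)furan
Conditions: TBSOTf (2.2 equiv), Et3N (3 equiv), CH2Cl2, 0 °C → rt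
Reagents that add atoms: tert-butyldimethylsilyl trifluoromethanesulfonate, CC(C)(C)[Si](C)(C)OS(=O)(=O)C(F)(F)F
Why: O-silylation of the enol followed by soft enolisation of the resulting 4-silyloxybutenolide (the standard butenolide to 2-silyloxyfuran conversion) should give the bis(silyloxy)furan, to be used freshly distilled.

Step 8
Reactants: 11 ynoate; 13 2,4-bis(tert-butyldimethylsilyloxy)furan
Product: 15 dimethyl (5R,6S)-5-[3,5-bis(tert-butyldimethylsilyloxy)-6-hydroxy-2-(methoxycarbonyl)phenyl]-2-oxo-5,6-dihydro-2H-pyran-4,6-dicarboxylate (cis), via oxanorbornadiene cycloadduct 14 (not isolated)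
Conditions: 13 (3 equiv), PhMe, 100 °C, sealed tube, Ar
Reagents that add atoms: none
Why: Furan 13, a cyclic member of the 1,3-dioxygenated diene family, should add as a normal-demand 4π partner across the ynoate of 11, its C5 (the terminus with the largest HOMO coefficient, vinylogous to the 2-silyloxy group and α to the 4-silyloxy group and ring oxygen) bonding to the ynoate β-carbon (future C4a) and its C2 to the α-carbon (future C8a), to give 7-oxanorbornadiene 14. The silyloxy-bearing bridgehead of 14 is a ketal carbon: its C–O bridge bond ionises, the bridge oxygen stays on the other bridgehead and loss of that bridgehead proton gives the C5 phenol, so the benzene ring is closed by a [4+2] cycloaddition (two C–C bonds) followed by C–O cleavage and tautomerisation. The closest known reaction type is the cycloaddition of 2-silyloxy- and 2-alkoxyfurans with acetylenic esters with ring-opening to phenols, applied here to a β-branched ynoate, which is the harder case. No stereocentre is created, the bridgehead centres of 14 being erased on aromatisation, and C5 and C6 of the pyranone are not touched because the medium is neutral and base-free (base would cause propargyl–allenyl isomerisation or eliminative lactone opening). The step needs regiocontrol, secured by the matched polarisation of the two partners (C8 oxygen next to the ester, free hydroxyl at C5), and chemoselectivity for the alkyne over the trisubstituted enoate of the pyranone, secured because a furan–alkene adduct is a strained oxanorbornene that reverts whereas the alkyne adduct is drained irreversibly by aromatisation.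

Step 9
Reactants: 15 bis-silylated aryl pyranone
Product: 18 (2E)-4-methoxy-3-[(3S,4R)-5,6,8-trihydroxy-3-(methoxycarbonyl)-1-oxo-3,4-dihydro-1H-2-benzopyran-4-yl]-4-oxobut-2-enoic acid (CNP0546035.1; 3,4-trans), via triol pyranone 16 (not isolated), via seco hydroxy acid 17 (not isolated)
Conditions: TFA/H2O/MeCN (degassed), Ar, rt → 45 °C
Reagents that add atoms: water, O
Why: Acid hydrolysis removes both aryl silyl ethers and reversibly opens the δ-lactone; the freed C3 hydroxyl should then lactonise irreversibly onto the ortho-hydroxy benzoate (six-membered ring, peri hydrogen bond) rather than onto the acrylate ester, where a five-membered lactone would force the cis carboxyvinyl group into allylic strain with the aryl-bearing C4, and the alkene geometry fixed by the pyranone ring becomes the E side chain with C3 and C4 unchanged.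

## Compound list

1 | dimethyl maleate | COC(=O)/C=C\C(=O)OC | starting material
2 | diphenyl phosphite | O=[PH](Oc1ccccc1)Oc1ccccc1 | starting material
3 | dimethyl 2-(diphenoxyphosphoryl)butanedioate (racemic) | COC(=O)CC(C(=O)OC)P(=O)(Oc1ccccc1)Oc1ccccc1 | intermediate
4 | 3-(trimethylsilyl)prop-2-ynal | C[Si](C)(C)C#CC=O | starting material
5 | dimethyl (2Z)-2-[3-(trimethylsilyl)prop-2-yn-1-ylidene]butanedioate | COC(=O)C/C(C(=O)OC)=C/C#C[Si](C)(C)C | intermediate
6 | methyl (2Z)-2-[2-(tert-butyldimethylsilyloxy)-2-methoxyethenyl]-5-(trimethylsilyl)pent-2-en-4-ynoate | COC(O[Si](C)(C)C(C)(C)C)=C/C(C(=O)OC)=C/C#C[Si](C)(C)C | intermediate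
7 | methyl glyoxylate | COC(=O)C=O | starting material
8 | dimethyl (5S,6S)-2-(tert-butyldimethylsilyloxy)-2-methoxy-5-[(trimethylsilyl)ethynyl]-5,6-dihydro-2H-pyran-4,6-dicarboxylate (cis; mixture at C2; not isolated) | COC(=O)C1=CC(OC)(O[Si](C)(C)C(C)(C)C)O[C@H](C(=O)OC)[C@@H]1C#C[Si](C)(C)C | intermediate
9 | dimethyl (5S,6S)-2-oxo-5-[(trimethylsilyl)ethynyl]-5,6-dihydro-2H-pyran-4,6-dicarboxylate (cis) | COC(=O)C1=CC(=O)O[C@H](C(=O)OC)[C@@H]1C#C[Si](C)(C)C | intermediate
10 | dimethyl (5R,6S)-5-ethynyl-2-oxo-5,6-dihydro-2H-pyran-4,6-dicarboxylate (cis) | COC(=O)C1=CC(=O)O[C@H](C(=O)OC)[C@@H]1C#C | intermediate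
11 | dimethyl (5R,6S)-5-(3-methoxy-3-oxoprop-1-yn-1-yl)-2-oxo-5,6-dihydro-2H-pyran-4,6-dicarboxylate (cis) | COC(=O)C1=CC(=O)O[C@H](C(=O)OC)[C@@H]1C#CC(=O)OC | intermediate
12 | tetronic acid | O=C1CC(=O)CO1 | starting material
13 | 2,4-bis(tert-butyldimethylsilyloxy)furan | CC(C)(C)[Si](C)(C)Oc1coc(O[Si](C)(C)C(C)(C)C)c1 | intermediate
14 | dimethyl (5R,6S)-5-[4,6-bis(tert-butyldimethylsilyloxy)-3-(methoxycarbonyl)-7-oxabicyclo[2.2.1]hepta-2,5-dien-2-yl]-2-oxo-5,6-dihydro-2H-pyran-4,6-dicarboxylate (bridgehead mixture; not isolated) | COC(=O)C1=CC(=O)O[C@H](C(=O)OC)[C@@H]1C2=C(C(=O)OC)C3(O[Si](C)(C)C(C)(C)C)C=C(O[Si](C)(C)C(C)(C)C)C2O3 | intermediate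
15 | dimethyl (5R,6S)-5-[3,5-bis(tert-butyldimethylsilyloxy)-6-hydroxy-2-(methoxycarbonyl)phenyl]-2-oxo-5,6-dihydro-2H-pyran-4,6-dicarboxylate (cis) | COC(=O)C1=CC(=O)O[C@H](C(=O)OC)[C@@H]1c2c(O)c(O[Si](C)(C)C(C)(C)C)cc(O[Si](C)(C)C(C)(C)C)c2C(=O)OC | intermediate
16 | dimethyl (5R,6S)-2-oxo-5-[2,3,5-trihydroxy-6-(methoxycarbonyl)phenyl]-5,6-dihydro-2H-pyran-4,6-dicarboxylate (cis; not isolated) | COC(=O)C1=CC(=O)O[C@H](C(=O)OC)[C@@H]1c2c(O)c(O)cc(O)c2C(=O)OC | intermediate
17 | (2E)-3-{(1R,2S)-2-hydroxy-3-methoxy-3-oxo-1-[2,3,5-trihydroxy-6-(methoxycarbonyl)phenyl]propyl}-4-methoxy-4-oxobut-2-enoic acid (not isolated) | COC(=O)/C(=C/C(=O)O)[C@@H](c1c(O)c(O)cc(O)c1C(=O)OC)[C@H](O)C(=O)OC | intermediate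
18 | (2E)-4-methoxy-3-[(3S,4R)-5,6,8-trihydroxy-3-(methoxycarbonyl)-1-oxo-3,4-dihydro-1H-2-benzopyran-4-yl]-4-oxobut-2-enoic acid | COC(=O)/C(=C/C(=O)O)[C@H]1c2c(O)c(O)cc(O)c2C(=O)O[C@@H]1C(=O)OC | target

## Step count and risks

Total steps: 9. Longest linear sequence: 8 (steps 1–6, 8, 9); step 7 is the one-step side branch.

**Step 8 (key cycloaddition).**
- What may go wrong: the furan must give up its aromaticity to attack a hindered, singly activated alkyne. If this is slow at 100 °C, thermal propargyl–allenyl isomerisation or epimerisation of 11, or conjugate addition of the furan to the enoate, could take over.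
- Fallback: set out from 11 and replace the furan by an open-chain diene of the same oxidation level.
  - Commercial methyl (tert-butyldimethylsilyloxy)acetate is condensed with the lithium enolate of methyl acetate (LDA, THF, −78 °C, crossed Claisen) to methyl 4-(tert-butyldimethylsilyloxy)-3-oxobutanoate F1.
  - TMSOTf/Et3N in Et2O at 0 °C should convert it into 4-(tert-butyldimethylsilyloxy)-1-methoxy-1,3-bis(trimethylsilyloxy)buta-1,3-diene F2.
  - This Chan-type diene should add to 11 in toluene at 60–80 °C with the same polarity (silyloxy-bearing terminus to the ynoate β-carbon) to give the cyclohexa-1,4-diene cycloadduct F3.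
  - F3 aromatises by loss of methanol to the tris-silylated aryl pyranone F4 (C5–OTBS, C6–OTMS, C8–OTMS).
  - Under the conditions of step 9, F4 loses all silyl groups and rejoins the route at 16, then 17 and 18.

**Step 4 (asymmetric hetero-Diels–Alder reaction).**
- What may go wrong: C–C bond formation may turn stepwise (open Mukaiyama-aldol pathway), which would erode endo and facial control and give trans-lactone, open-chain adducts or low enantiomeric purity.
- Fallback: set out from 6 and 7 and separate the two tasks.
  - Relative configuration would be set by a pericyclic, endo-selective Eu(fod)3-catalysed cycloaddition (CH2Cl2, rt; then catalytic TFA). This passes through the racemic ortho ester (8 together with its enantiomer F5) to the racemic cis-lactone (9 together with its enantiomer F6).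
  - Absolute configuration would come from preparative chromatography on a chiral stationary phase (amylose tris(3,5-dimethylphenylcarbamate)); 9 re-enters the route at step 5.

**Step 9 (deprotection and lactone interchange).**
- What may go wrong: the hydroxyl released on opening may partition between the benzoate, the acrylate ester (five-membered lactone) and re-closure to the pyranone. Opening under acid may be slow enough for methyl esters to hydrolyse, and the hydroxyquinol may oxidise in air.
- Fallback: set out from 15 and split the step, opening the lactone by carboxylate formation instead of acid equilibrium.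
  - Et3N·3HF in MeCN at 0 °C → rt should give triol pyranone 16, isolated under argon.
  - 16 is then stirred in degassed phosphate buffer (pH 7.5)/MeCN with sodium ascorbate at 25–37 °C. Ionisation of the fumaric half-acid pulls the lactone open to 17 (as its carboxylate), which also deactivates the neighbouring acrylate ester. The C3 hydroxyl is acylated by the salicylate-type methyl ester under intramolecular general-base assistance from the C8 phenoxide.
  - Acidification to pH 2 and extraction should give 18; recovered pyranone is recycled.

Further compounds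
F1 | step 8 | methyl 4-(tert-butyldimethylsilyloxy)-3-oxobutanoate | COC(=O)CC(=O)CO[Si](C)(C)C(C)(C)C
F2 | step 8 | 4-(tert-butyldimethylsilyloxy)-1-methoxy-1,3-bis(trimethylsilyloxy)buta-1,3-diene | COC(O[Si](C)(C)C)=CC(O[Si](C)(C)C)=CO[Si](C)(C)C(C)(C)C
F3 | step 8 | dimethyl (5R,6S)-5-[6-(tert-butyldimethylsilyloxy)-3-methoxy-2-(methoxycarbonyl)-3,5-bis(trimethylsilyloxy)cyclohexa-1,4-dien-1-yl]-2-oxo-5,6-dihydro-2H-pyran-4,6-dicarboxylate | COC(=O)C1=CC(=O)O[C@H](C(=O)OC)[C@@H]1C2=C(C(=O)OC)C(OC)(O[Si](C)(C)C)C=C(O[Si](C)(C)C)C2O[Si](C)(C)C(C)(C)C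
F4 | step 8 | dimethyl (5R,6S)-5-[2-(tert-butyldimethylsilyloxy)-6-(methoxycarbonyl)-3,5-bis(trimethylsilyloxy)phenyl]-2-oxo-5,6-dihydro-2H-pyran-4,6-dicarboxylate | COC(=O)C1=CC(=O)O[C@H](C(=O)OC)[C@@H]1c2c(O[Si](C)(C)C(C)(C)C)c(O[Si](C)(C)C)cc(O[Si](C)(C)C)c2C(=O)OC
F5 | step 4 | dimethyl (5R,6R)-2-(tert-butyldimethylsilyloxy)-2-methoxy-5-[(trimethylsilyl)ethynyl]-5,6-dihydro-2H-pyran-4,6-dicarboxylate (enantiomer of 8) | COC(=O)C1=CC(OC)(O[Si](C)(C)C(C)(C)C)O[C@@H](C(=O)OC)[C@H]1C#C[Si](C)(C)C
F6 | step 4 | dimethyl (5R,6R)-2-oxo-5-[(trimethylsilyl)ethynyl]-5,6-dihydro-2H-pyran-4,6-dicarboxylate (enantiomer of 9) | COC(=O)C1=CC(=O)O[C@@H](C(=O)OC)[C@H]1C#C[Si](C)(C)C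
F0 | step 9 | none | none
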